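**Strategy.** Ring A (C1–C5, C10) is read as the intramolecular [4+2] adduct of an open-chain dienyne: a C2=C3–C4=C5 diene and a terminal C10≡C1 alkyne held together by the four carbons C6–C9 that become ring B. One rhodium-catalysed enantioselective cycloaddition makes C5–C10 and C1–C2, closes both rings and sets the quaternary C5. It exploits the fact that C5 is the all-carbon junction of rings A and B and that C10 stays sp2 beside the C8 carbonyl. The precursor is a β-keto ester that already carries the lactate-derived (S)-propanoate arm on C7. Radical hydrogenation, dehydrogenation, C1 γ-hydroxylation and angeloylation complete the target.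

Key step: step 8

Remark on numbering: C1–C15 in the discussion are eremophilane numbers (C1 bears the angelate, C4 and C5 the methyls, C7 the propanoate arm, C8 the ketone, C11 the propanoate CH); locants inside compound names are IUPAC locants.

Remark: the facial sense of the bisphospholane–rhodium catalyst on this new substrate is not known in advance; both antipodes of the ligand are commercial, and whichever delivers 16 is taken, as the first run will show.

**Step 1**
Reactants: 1 prop-2-yn-1-ol; 2 bromoethene
Product: 3 pent-4-en-2-yn-1-ol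
Conditions: Pd(PPh3)2Cl2 (2 mol%), CuI (4 mol%), i-Pr2NH, THF, 0 °C to rt
Reagents that add atoms: none
Why: Sonogashira coupling of the terminal alkyne with the vinyl bromide; no stereocentre is formed.

**Step 2**
Reactants: 3 pent-4-en-2-yn-1-ol
Product: 5 (2E)-2,3-dimethylpenta-2,4-dien-1-ol, via dienylmagnesium chelate 4 (not isolated)
Conditions: MeMgBr (3 equiv), CuI (10 mol%), THF, −10 °C to rt; then MeI, 0 °C to rt; aq. NH4Cl
Reagents that add atoms: methylmagnesium bromide C[Mg]Br; iodomethane CI
Why: Copper-catalysed anti-carbomagnesiation of the propargylic alkoxide puts methyl on the alkyne carbon next to CH2O and magnesium trans to it in a five-membered chelate, and methylation of that C–Mg bond with retention should give the tetrasubstituted alkene with CH2OH trans to vinyl (2E).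

**Step 3**
Reactants: 5 (2E)-2,3-dimethylpenta-2,4-dien-1-ol
Product: 6 (3E)-5-bromo-3,4-dimethylpenta-1,3-diene
Conditions: PBr3 (0.4 equiv), pyridine (cat.), Et2O, −20 °C; used at once
Reagents that add atoms: phosphorus tribromide BrP(Br)Br
Why: Bromide displaces the activated primary allylic oxygen (SN2), and the conjugated primary bromide is also the preferred allylic isomer, so the (E)-alkene is kept.

**Step 4**
Reactants: 7 but-3-ynoic acid; 8 3-tert-butoxy-3-oxopropanoic acid (mono-tert-butyl malonate)
Product: 11 tert-butyl 3-oxohex-5-ynoate, via 1-(but-3-ynoyl)imidazole 9 (not isolated), via magnesium bis(mono-tert-butyl malonate) 10 (not isolated)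
Conditions: 7, CDI, THF, 0 °C to rt; separately 8, Mg(OEt)2, THF; combine, rt; 1 M HCl work-up
Reagents that add atoms: none
Why: Masamune–Claisen C-acylation of the neutral magnesium malonate half-ester by the acyl imidazole, followed by loss of CO2, gives the β-keto ester without the base that would isomerize the propargyl ketone to an allene.

**Step 5**
Reactants: 12 methyl (2S)-2-hydroxypropanoate (methyl (S)-lactate)
Product: 13 methyl (2S)-2-{[(trifluoromethyl)sulfonyl]oxy}propanoate
Conditions: Tf2O, 2,6-lutidine, CH2Cl2, −78 to 0 °C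
Reagents that add atoms: trifluoromethanesulfonic anhydride O=S(=O)(OS(=O)(=O)C(F)(F)F)C(F)(F)F
Why: O-sulfonylation touches no bond at the stereocentre, so the (S) configuration is retained.

**Step 6**
Reactants: 11 tert-butyl 3-oxohex-5-ynoate; 13 methyl (2S)-2-{[(trifluoromethyl)sulfonyl]oxy}propanoate
Product: 14 1-tert-butyl 4-methyl (3S)-2-(but-3-ynoyl)-3-methylbutanedioate (both C2 epimers)
Conditions: NaH (1.0 equiv), THF, 0 °C; then 13, −20 °C to rt
Reagents that add atoms: none
Why: The soft sodium enolate of the β-keto ester displaces the α-carbonyl triflate by SN2 with inversion, which should turn the lactate carbon into C11 with the configuration of the target (still S because the priorities change).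

**Step 7**
Reactants: 14 1-tert-butyl 4-methyl (3S)-2-(but-3-ynoyl)-3-methylbutanedioate; 6 (3E)-5-bromo-3,4-dimethylpenta-1,3-diene
Product: 15 1-tert-butyl 4-methyl (3S)-2-(but-3-ynoyl)-2-[(2E)-2,3-dimethylpenta-2,4-dien-1-yl]-3-methylbutanedioate (both C2 epimers)
Conditions: NaH (0.98 equiv), THF/DMF, 0 °C to rt
Reagents that add atoms: none
Why: C-allylation of the stabilized enolate at the primary allylic bromide (SN2) builds quaternary C7, whose configuration is inconsequential because C7 later becomes sp2; the slight deficit of base protects the propargyl ketone.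

**Step 8**
Reactants: 15 1-tert-butyl 4-methyl (3S)-2-(but-3-ynoyl)-2-[(2E)-2,3-dimethylpenta-2,4-dien-1-yl]-3-methylbutanedioate
Product: 16 tert-butyl (8aR)-2-[(2S)-1-methoxy-1-oxopropan-2-yl]-8,8a-dimethyl-3-oxo-1,2,3,4,6,8a-hexahydronaphthalene-2-carboxylate (both C2 epimers)
Conditions: [Rh(nbd)2]SbF6 (5 mol%), 1,2-bis(trans-2,5-dimethylphospholan-1-yl)benzene (6 mol%, the enantiomer found to give the required C5 configuration), 1,2-dichloroethane (0.02 M), 40 °C
Reagents that add atoms: none
Why: Cationic monovalent rhodium binds the s-cis diene and the alkyne of 15, oxidative cyclization joins the internal alkyne carbon C10 to the fully substituted diene terminus C5 to give a σ-vinyl/π-allyl rhodacycle, and C(sp2)–C(sp3) reductive elimination then joins C1 to C2 and releases the 1,4-cyclohexadiene 16. The closest known reaction type is the rhodium- or nickel-catalysed intramolecular [4+2] cycloaddition of unactivated 1,3-diene-ynes, which has an enantioselective bisphospholane–rhodium version. Ring B closes in the oxidative-cyclization event as a six-membered carbocycle across the four-atom tether C6–C9 (exo with respect to the alkyne, helped by the gem-disubstituted C7), and ring A closes by reductive elimination from the seven-membered metallacycle, a formal [4+2] closure. The only new stereocentre, quaternary C5, is set by the chiral bisphospholane, which differentiates the two faces of the C4=C5 terminus in the C5–C10 bond-forming event; both C7 epimers of 15 should follow the catalyst because the two C7 substituents are of similar size. The step needs periselectivity for [4+2] over alkyne oligomerization and propargyl-to-allenyl ketone isomerization, secured by high dilution, a base-free medium and the quaternary C7 that removes the acidic β-dicarbonyl proton, and it needs the (E)-tether geometry fixed in step 2 so that only the methyl sits inside the s-cis diene. Any C5-epimeric adduct is a diastereomer, because C11 is fixed, and can be removed at dienone 19.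

**Step 9**
Reactants: 16 tert-butyl (8aR)-2-[(2S)-1-methoxy-1-oxopropan-2-yl]-8,8a-dimethyl-3-oxo-1,2,3,4,6,8a-hexahydronaphthalene-2-carboxylate
Product: 17 tert-butyl (4aS,8S,8aR)-2-[(2S)-1-methoxy-1-oxopropan-2-yl]-8,8a-dimethyl-3-oxodecahydronaphthalene-2-carboxylate (trans-fused; both C2 epimers)
Conditions: Mn(dpm)3 (dpm = 2,2,6,6-tetramethylheptane-3,5-dionate, 10 mol%), PhSiH3, t-BuOOH, i-PrOH, rt
Reagents that add atoms: none
Why: Mukaiyama-type metal-hydride hydrogen-atom-transfer hydrogenation reduces both trisubstituted alkenes through tertiary radicals at C10 and C4, which should take hydrogen axially from the face opposite the pseudo-axial C5 methyl, giving the trans ring fusion and the C4 methyl cis to the C5 methyl.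

**Step 10**
Reactants: 17 tert-butyl (4aS,8S,8aR)-2-[(2S)-1-methoxy-1-oxopropan-2-yl]-8,8a-dimethyl-3-oxodecahydronaphthalene-2-carboxylate
Product: 18 methyl (2S)-2-[(4aS,8S,8aR)-8,8a-dimethyl-3-oxodecahydronaphthalen-2-yl]propanoate (both C2 epimers)
Conditions: TsOH·H2O (0.2 equiv), toluene, 90 °C
Reagents that add atoms: none
Why: Acid-catalysed loss of 2-methylpropene from the tert-butyl ester and decarboxylation of the β-keto acid leave the methyl ester and C11 untouched.

**Step 11**
Reactants: 18 methyl (2S)-2-[(4aS,8S,8aR)-8,8a-dimethyl-3-oxodecahydronaphthalen-2-yl]propanoate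
Product: 19 methyl (2S)-2-[(8S,8aS)-8,8a-dimethyl-3-oxo-3,5,6,7,8,8a-hexahydronaphthalen-2-yl]propanoate
Conditions: IBX (3 equiv), DMSO/toluene, 70 °C
Reagents that add atoms: none
Why: Twofold IBX α,β-dehydrogenation of the ketone on both sides gives the cross-conjugated dienone (quaternary C5 blocks aromatization), erasing the C7 and C10 stereocentres.

**Step 12**
Reactants: 19 methyl (2S)-2-[(8S,8aS)-8,8a-dimethyl-3-oxo-3,5,6,7,8,8a-hexahydronaphthalen-2-yl]propanoate
Product: 20 methyl (2S)-2-[(8S,8aS)-3-{[tert-butyl(dimethyl)silyl]oxy}-8,8a-dimethyl-6,7,8,8a-tetrahydronaphthalen-2-yl]propanoate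
Conditions: TBSOTf (1.1 equiv), Et3N, CH2Cl2, −78 to 0 °C; filtered through basic alumina and used directly
Reagents that add atoms: tert-butyldimethylsilyl trifluoromethanesulfonate CC(C)(C)[Si](C)(C)OS(=O)(=O)C(F)(F)F
Why: Soft enolization of the dienone can only remove the γ-hydrogen at C1 (both α-carbons are sp2), giving the linear silyl trienol ether.

**Step 13**
Reactants: 20 methyl (2S)-2-[(8S,8aS)-3-{[tert-butyl(dimethyl)silyl]oxy}-8,8a-dimethyl-6,7,8,8a-tetrahydronaphthalen-2-yl]propanoate
Product: 21 methyl (2S)-2-[(5R,8S,8aS)-5-hydroxy-8,8a-dimethyl-3-oxo-3,5,6,7,8,8a-hexahydronaphthalen-2-yl]propanoate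
Conditions: dimethyldioxirane (1.05 equiv), acetone/CH2Cl2, −78 °C; then AcOH, THF/H2O, 0 °C
Reagents that add atoms: dimethyldioxirane CC1(C)OO1
Why: Vinylogous Rubottom oxidation: the oxidant should attack the terminal C10=C1 bond of the trienol ether axially on the face of the C5 methyl (the same stereoelectronic course as 6β-hydroxylation of steroidal dienol ethers), and epoxide opening with desilylation gives the 1β-alcohol.

**Step 14**
Reactants: 21 methyl (2S)-2-[(5R,8S,8aS)-5-hydroxy-8,8a-dimethyl-3-oxo-3,5,6,7,8,8a-hexahydronaphthalen-2-yl]propanoate; 22 (2Z)-2-methylbut-2-enoic acid (angelic acid)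
Product: 24 methyl (2S)-2-[(5R,8S,8aS)-8,8a-dimethyl-5-{[(2Z)-2-methylbut-2-enoyl]oxy}-3-oxo-3,5,6,7,8,8a-hexahydronaphthalen-2-yl]propanoate (the target), via angelic 2,4,6-trichlorobenzoic anhydride 23 (not isolated)
Conditions: 22, 2,4,6-trichlorobenzoyl chloride, Et3N, toluene, rt; then 21, toluene, 80 °C (no DMAP)
Reagents that add atoms: none
Why: Yamaguchi esterification through the mixed anhydride acylates the hindered allylic alcohol with retention at C1, and leaving out nucleophilic catalysts should avoid Z-to-E isomerization to the tiglate.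

**Compound list**

1 | prop-2-yn-1-ol | C#CCO | starting material
2 | bromoethene | C=CBr | starting material
3 | pent-4-en-2-yn-1-ol | C=CC#CCO | intermediate
4 | dienylmagnesium chelate (bromomagnesium alkoxide of the C3-magnesiated dienol) | C=C/C([Mg]Br)=C(\C)CO[Mg]Br | intermediate
5 | (2E)-2,3-dimethylpenta-2,4-dien-1-ol | C=C/C(C)=C(\C)CO | intermediate
6 | (3E)-5-bromo-3,4-dimethylpenta-1,3-diene | C=C/C(C)=C(\C)CBr | intermediate
7 | but-3-ynoic acid | C#CCC(=O)O | starting material
8 | 3-tert-butoxy-3-oxopropanoic acid | CC(C)(C)OC(=O)CC(=O)O | starting material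
9 | 1-(but-3-ynoyl)imidazole | C#CCC(=O)n1ccnc1 | intermediate
10 | magnesium bis(mono-tert-butyl malonate) | CC(C)(C)OC(=O)CC(=O)[O-].CC(C)(C)OC(=O)CC(=O)[O-].[Mg+2] | intermediate
11 | tert-butyl 3-oxohex-5-ynoate | C#CCC(=O)CC(=O)OC(C)(C)C | intermediate
12 | methyl (2S)-2-hydroxypropanoate | C[C@H](O)C(=O)OC | starting material
13 | methyl (2S)-2-{[(trifluoromethyl)sulfonyl]oxy}propanoate | C[C@H](OS(=O)(=O)C(F)(F)F)C(=O)OC | intermediate
14 | 1-tert-butyl 4-methyl (3S)-2-(but-3-ynoyl)-3-methylbutanedioate (C2 epimers) | C#CCC(=O)C([C@H](C)C(=O)OC)C(=O)OC(C)(C)C | intermediate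
15 | 1-tert-butyl 4-methyl (3S)-2-(but-3-ynoyl)-2-[(2E)-2,3-dimethylpenta-2,4-dien-1-yl]-3-methylbutanedioate (C2 epimers) | C#CCC(=O)C(C/C(C)=C(\C)C=C)([C@H](C)C(=O)OC)C(=O)OC(C)(C)C | intermediate
16 | tert-butyl (8aR)-2-[(2S)-1-methoxy-1-oxopropan-2-yl]-8,8a-dimethyl-3-oxo-1,2,3,4,6,8a-hexahydronaphthalene-2-carboxylate (C2 epimers) | C1CC=C(C)[C@@]2(C)CC(C(=O)OC(C)(C)C)([C@H](C)C(=O)OC)C(=O)CC2=1 | intermediate
17 | tert-butyl (4aS,8S,8aR)-2-[(2S)-1-methoxy-1-oxopropan-2-yl]-8,8a-dimethyl-3-oxodecahydronaphthalene-2-carboxylate (C2 epimers) | C1CC[C@H](C)[C@@]2(C)CC(C(=O)OC(C)(C)C)([C@H](C)C(=O)OC)C(=O)C[C@H]12 | intermediate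
18 | methyl (2S)-2-[(4aS,8S,8aR)-8,8a-dimethyl-3-oxodecahydronaphthalen-2-yl]propanoate (C2 epimers) | C1CC[C@H](C)[C@@]2(C)CC([C@H](C)C(=O)OC)C(=O)C[C@H]12 | intermediate
19 | methyl (2S)-2-[(8S,8aS)-8,8a-dimethyl-3-oxo-3,5,6,7,8,8a-hexahydronaphthalen-2-yl]propanoate | C1CC[C@H](C)[C@@]2(C)C=C([C@H](C)C(=O)OC)C(=O)C=C12 | intermediate
20 | methyl (2S)-2-[(8S,8aS)-3-{[tert-butyl(dimethyl)silyl]oxy}-8,8a-dimethyl-6,7,8,8a-tetrahydronaphthalen-2-yl]propanoate | C1CC[C@H](C)[C@@]2(C)C=C([C@H](C)C(=O)OC)C(O[Si](C)(C)C(C)(C)C)=CC2=1 | intermediate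
21 | methyl (2S)-2-[(5R,8S,8aS)-5-hydroxy-8,8a-dimethyl-3-oxo-3,5,6,7,8,8a-hexahydronaphthalen-2-yl]propanoate | O[C@@H]1CC[C@H](C)[C@@]2(C)C=C([C@H](C)C(=O)OC)C(=O)C=C12 | intermediate
22 | (2Z)-2-methylbut-2-enoic acid | C/C=C(/C)C(=O)O | starting material
23 | (2Z)-2-methylbut-2-enoic 2,4,6-trichlorobenzoic anhydride | C/C=C(/C)C(=O)OC(=O)c1c(Cl)cc(Cl)cc1Cl | intermediate
24 | methyl (2S)-2-[(5R,8S,8aS)-8,8a-dimethyl-5-{[(2Z)-2-methylbut-2-enoyl]oxy}-3-oxo-3,5,6,7,8,8a-hexahydronaphthalen-2-yl]propanoate | C/C=C(/C)C(=O)O[C@@H]1CC[C@H](C)[C@@]2(C)C=C([C@H](C)C(=O)OC)C(=O)C=C12 | target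

**Step count.** 14 steps in total. The longest linear sequence is 11 steps (steps 1–3, then 7–14).

**Steps most likely to fail**

1. Step 8 (key step). The oxidative cyclization may stall because the inside methyl on the fully substituted diene terminus disfavours s-cis binding, the terminal alkyne may oligomerize, or the chiral ligand may not discriminate the two diene faces well enough. Fallback, setting out from 15 and returning at 19: the cyclization is run without chiral information using zerovalent nickel (Ni(cod)2, tris(2-biphenylyl) phosphite, THF, rt to 60 °C), a known achiral catalyst for dienyne [4+2] reactions at hindered termini. The stereocentre C11, already in place from lactate, then serves as an internal resolving handle. Compound 15 gives 16 together with its ring epimer tert-butyl (8aS)-2-[(2S)-1-methoxy-1-oxopropan-2-yl]-8,8a-dimethyl-3-oxo-1,2,3,4,6,8a-hexahydronaphthalene-2-carboxylate F1. The mixture is taken through steps 9–11, the epimeric series passing through tert-butyl (4aR,8R,8aS)-2-[(2S)-1-methoxy-1-oxopropan-2-yl]-8,8a-dimethyl-3-oxodecahydronaphthalene-2-carboxylate F2 and methyl (2S)-2-[(4aR,8R,8aS)-8,8a-dimethyl-3-oxodecahydronaphthalen-2-yl]propanoate F3. At the dienone stage only two diastereomers remain, and 19 is separated by chromatography or crystallization from methyl (2S)-2-[(8R,8aR)-8,8a-dimethyl-3-oxo-3,5,6,7,8,8a-hexahydronaphthalen-2-yl]propanoate F4.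

2. Step 13. The oxidant may attack the silyl enol ether carbon C9 instead of the remote C10=C1 bond, it may approach from the face opposite the C5 methyl, or C11 may epimerize during the preceding silylation.

3. Step 9. Hydrogen-atom delivery to the C4 radical may lack face selectivity if the C3=C4 alkene is reduced before the ring fusion is set, which would erode the cis relationship of the two methyls. Fallback, setting out from 16 and returning at 18: TsOH in toluene at 90 °C removes the tert-butyl ester with decarboxylation and moves the β,γ-alkene into conjugation, giving methyl (2S)-2-[(8aR)-8,8a-dimethyl-3-oxo-1,2,3,5,6,8a-hexahydronaphthalen-2-yl]propanoate F5. Birch-type reduction of the enone (Li, NH3/THF, t-BuOH 1 equiv, −78 °C, short contact) fixes the trans ring fusion in methyl (2S)-2-[(4aS,8aS)-8,8a-dimethyl-3-oxo-1,2,3,4,4a,5,6,8a-octahydronaphthalen-2-yl]propanoate F6. Hydrogenation of the remaining C3=C4 alkene (H2, Pd/C, EtOAc) should then occur from the face opposite the axial C5 methyl of the rigid trans-decalin, giving 18.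

**Further compounds**

F1 | step 8 | tert-butyl (8aS)-2-[(2S)-1-methoxy-1-oxopropan-2-yl]-8,8a-dimethyl-3-oxo-1,2,3,4,6,8a-hexahydronaphthalene-2-carboxylate | C1CC=C(C)[C@]2(C)CC(C(=O)OC(C)(C)C)([C@H](C)C(=O)OC)C(=O)CC2=1
F2 | step 8 | tert-butyl (4aR,8R,8aS)-2-[(2S)-1-methoxy-1-oxopropan-2-yl]-8,8a-dimethyl-3-oxodecahydronaphthalene-2-carboxylate | C1CC[C@@H](C)[C@]2(C)CC(C(=O)OC(C)(C)C)([C@H](C)C(=O)OC)C(=O)C[C@@H]12
F3 | step 8 | methyl (2S)-2-[(4aR,8R,8aS)-8,8a-dimethyl-3-oxodecahydronaphthalen-2-yl]propanoate | C1CC[C@@H](C)[C@]2(C)CC([C@H](C)C(=O)OC)C(=O)C[C@@H]12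
F4 | step 8 | methyl (2S)-2-[(8R,8aR)-8,8a-dimethyl-3-oxo-3,5,6,7,8,8a-hexahydronaphthalen-2-yl]propanoate | C1CC[C@@H](C)[C@]2(C)C=C([C@H](C)C(=O)OC)C(=O)C=C12
F5 | step 9 | methyl (2S)-2-[(8aR)-8,8a-dimethyl-3-oxo-1,2,3,5,6,8a-hexahydronaphthalen-2-yl]propanoate | C1CC=C(C)[C@@]2(C)CC([C@H](C)C(=O)OC)C(=O)C=C12
F6 | step 9 | methyl (2S)-2-[(4aS,8aS)-8,8a-dimethyl-3-oxo-1,2,3,4,4a,5,6,8a-octahydronaphthalen-2-yl]propanoate | C1CC=C(C)[C@@]2(C)CC([C@H](C)C(=O)OC)C(=O)C[C@H]12
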